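Ring C is cut at C3–C4 and O1–C8a. On ring A, benzylic C4 and aryl C8a are 1,3-related through C4a; across C2, C3 and O1 are 1,3-related exactly as the carbon and oxygen termini of an aryl ketone enolate. The key step therefore joins the enolate of 3,4-bis(benzyloxy)acetophenone (ring B, C2, C3, O1) with 2-bromo-4,6-bis(benzyloxy)benzyl bromide (ring A, C4) in one flask. C-Benzylation makes C3–C4 and copper-catalysed enolate O-arylation makes O1–C8a, giving an achiral flav-2-ene. Asymmetric hydroboration then sets C2, and oxidation followed by cis-selective reduction sets C3 before esterification and debenzylation.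

Key step: step 4

Remark: the facial sense of the pinene-derived borane in step 5 is assumed to follow its known behaviour with 1-arylcycloalkenes; should 9 respond in the opposite sense, the borane from (−)-α-pinene would be used.

Step 1
Reactants: 1 1,3-bis(benzyloxy)-5-bromobenzene
Product: 3 2,4-bis(benzyloxy)-6-bromobenzaldehyde, via aryl iminium chloride 2 (not isolated)
Conditions: POCl3, DMF, 0 to 80 °C; then ice–water
Reagents that add atoms: N,N-dimethylformamide CN(C)C=O (formyl carbon); water O (carbonyl oxygen)
Why: Vilsmeier–Haack formylation, in which the chloroiminium electrophile should attack the position para to one benzyloxy group and ortho to the other (next to bromine), the site preferred in 5-substituted resorcinol diethers over the crowded position between the two ethers, and hydrolysis of iminium 2 releases the aldehyde.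

Step 2
Reactants: 3 2,4-bis(benzyloxy)-6-bromobenzaldehyde
Product: 4 [2,4-bis(benzyloxy)-6-bromophenyl]methanol
Conditions: NaBH4, THF–MeOH, 0 °C
Reagents that add atoms: none
Why: Borohydride reduction of an aryl aldehyde to the benzylic alcohol, which leaves the aryl bromide and the benzyl ethers untouched.

Step 3
Reactants: 4 [2,4-bis(benzyloxy)-6-bromophenyl]methanol
Product: 5 1,5-bis(benzyloxy)-3-bromo-2-(bromomethyl)benzene
Conditions: PBr3, CH2Cl2, 0 °C; used crude at once
Reagents that add atoms: phosphorus tribromide BrP(Br)Br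
Why: Bromination of a benzylic alcohol with PBr3 through the phosphite ester and bromide displacement, run cold and used immediately because the electron-rich benzylic bromide is labile.

Step 4
Reactants: 6 1-[3,4-bis(benzyloxy)phenyl]ethan-1-one, 5 1,5-bis(benzyloxy)-3-bromo-2-(bromomethyl)benzene
Product: 9 5,7-bis(benzyloxy)-2-[3,4-bis(benzyloxy)phenyl]-4H-chromene, via lithium enolate 7 (not isolated), via bromo ketone 8 (not isolated)
Conditions: LiN(SiMe3)2, THF, −78 °C; add 5, −78 to 0 °C; then NaOt-Bu, CuI (10 mol %), 1,10-phenanthroline (20 mol %), toluene, 90 °C, same flask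
Reagents that add atoms: none
Why: LiN(SiMe3)2 converts 6 into lithium enolate 7, whose carbon terminus displaces the benzylic bromide of 5 (SN2 enolate alkylation) to form C3–C4 in ketone 8; NaOt-Bu then regenerates the enolate, and monovalent copper inserts into the C8a–Br bond and couples it with the enolate oxygen (Ullmann-type C–O coupling) to form O1–C8a. The closest known reaction type is the tandem C-benzylation/copper-catalysed O-arylation of 1,3-dicarbonyl compounds with 2-bromobenzyl bromides to 4H-chromenes, together with the copper-catalysed intramolecular enolate O-arylation of 2-haloaryl ketones to benzofurans. The pyran ring closes in a 6-exo sense by attack of O1 on C8a, with the C8a–Br bond outside the new ring. No stereocentre is formed, because C2 and C3 emerge as the enol-ether double bond. The step needs C- before O-alkylation (lithium enolate in THF, soft benzylic bromide), mono-alkylation (slight excess of 7, low temperature) and O- rather than C-arylation, which the tether secures because C3–C8a closure would give a four-membered ring, while the (Z)-enolate geometry favoured for aryl ketones places O1 cis to the CH2 arm. The benzylic bromide should react first because the aryl bromide is inert until copper and heat are applied.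

Step 5
Reactants: 9 5,7-bis(benzyloxy)-2-[3,4-bis(benzyloxy)phenyl]-4H-chromene
Product: 11 (2R,3S)-5,7-bis(benzyloxy)-2-[3,4-bis(benzyloxy)phenyl]chroman-3-ol, via alkylborane 10 (not isolated)
Conditions: freshly prepared IpcBH2 from (+)-α-pinene, THF, −25 °C; then NaOH, H2O2, 0 °C to rt
Reagents that add atoms: hydrogen peroxide OO (the C3 oxygen); monoisopinocampheylborane C[C@H]1[C@H]([BH2])C[C@@H]2C[C@H]1C2(C)C (its boron and terpene part remain only in 10)
Why: Brown asymmetric hydroboration–oxidation, in which the chiral borane adds H and B syn across the trisubstituted enol-ether double bond with boron at C3 (β to O1, away from the aryl-bearing carbon); the pinane skeleton should select the alkene face as it does for 1-arylcycloalkenes, setting C2 as R and C3 as S in 11 (2,3-trans), and C–B oxidation proceeds with retention, with recrystallisation of 11 available to raise enantiomeric purity.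

Step 6
Reactants: 11 (2R,3S)-5,7-bis(benzyloxy)-2-[3,4-bis(benzyloxy)phenyl]chroman-3-ol
Product: 12 (2R)-5,7-bis(benzyloxy)-2-[3,4-bis(benzyloxy)phenyl]chroman-3-one
Conditions: Dess–Martin periodinane, CH2Cl2, 0 °C to rt; used directly
Reagents that add atoms: none
Why: Dess–Martin oxidation of the secondary alcohol under near-neutral conditions should give the flavan-3-one without enolisation at C2, so the C2 configuration is kept.

Step 7
Reactants: 12 (2R)-5,7-bis(benzyloxy)-2-[3,4-bis(benzyloxy)phenyl]chroman-3-one
Product: 13 (2R,3R)-5,7-bis(benzyloxy)-2-[3,4-bis(benzyloxy)phenyl]chroman-3-ol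
Conditions: LiBH(s-Bu)3 (L-Selectride), THF, −78 °C; then H2O
Reagents that add atoms: none
Why: Bulky-hydride reduction of a cyclic ketone, in which the hydride should reach C3 from the face opposite the C2 aryl group, so the new hydroxyl is cis to the aryl (3R) under substrate control from C2, at a temperature where C2 is not enolised.

Step 8
Reactants: 13 (2R,3R)-5,7-bis(benzyloxy)-2-[3,4-bis(benzyloxy)phenyl]chroman-3-ol, 14 4-(benzyloxy)benzoyl chloride
Product: 15 (2R,3R)-5,7-bis(benzyloxy)-2-[3,4-bis(benzyloxy)phenyl]chroman-3-yl 4-(benzyloxy)benzoate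
Conditions: Et3N, DMAP (cat.), CH2Cl2, 0 °C to rt
Reagents that add atoms: none
Why: DMAP-catalysed acylation of the hindered axial 3-hydroxyl through the N-acylpyridinium ion, which touches neither stereocentre.

Step 9
Reactants: 15 (2R,3R)-5,7-bis(benzyloxy)-2-[3,4-bis(benzyloxy)phenyl]chroman-3-yl 4-(benzyloxy)benzoate
Product: 16 epicatechin 3-O-p-hydroxybenzoate
Conditions: H2 (1 atm), Pd(OH)2/C, THF–MeOH, rt
Reagents that add atoms: none
Why: Hydrogenolysis over Pearlman's catalyst should cleave the five benzyl ethers while the aryl ester and the ring C2–O1 ether survive at 1 atm and room temperature.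

Compound list

1 | 1,3-bis(benzyloxy)-5-bromobenzene | Brc1cc(OCc2ccccc2)cc(OCc2ccccc2)c1 | starting material
2 | [2,4-bis(benzyloxy)-6-bromophenyl]methylidene-dimethyliminium chloride (not isolated) | C[N+](C)=Cc1c(Br)cc(OCc2ccccc2)cc1OCc1ccccc1.[Cl-] | intermediate
3 | 2,4-bis(benzyloxy)-6-bromobenzaldehyde | O=Cc1c(Br)cc(OCc2ccccc2)cc1OCc1ccccc1 | intermediate
4 | [2,4-bis(benzyloxy)-6-bromophenyl]methanol | OCc1c(Br)cc(OCc2ccccc2)cc1OCc1ccccc1 | intermediate
5 | 1,5-bis(benzyloxy)-3-bromo-2-(bromomethyl)benzene | BrCc1c(Br)cc(OCc2ccccc2)cc1OCc1ccccc1 | intermediate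
6 | 1-[3,4-bis(benzyloxy)phenyl]ethan-1-one | CC(=O)c1ccc(OCc2ccccc2)c(OCc2ccccc2)c1 | starting material
7 | lithium 1-[3,4-bis(benzyloxy)phenyl]ethen-1-olate (not isolated) | [Li+].[O-]C(=C)c1ccc(OCc2ccccc2)c(OCc2ccccc2)c1 | intermediate
8 | 1-[3,4-bis(benzyloxy)phenyl]-3-[2,4-bis(benzyloxy)-6-bromophenyl]propan-1-one (not isolated) | O=C(CCc1c(Br)cc(OCc2ccccc2)cc1OCc1ccccc1)c1ccc(OCc2ccccc2)c(OCc2ccccc2)c1 | intermediate
9 | 5,7-bis(benzyloxy)-2-[3,4-bis(benzyloxy)phenyl]-4H-chromene | C1(c2ccc(OCc3ccccc3)c(OCc3ccccc3)c2)=CCc2c(OCc3ccccc3)cc(OCc3ccccc3)cc2O1 | intermediate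
10 | isopinocampheyl[(2S,3S)-5,7-bis(benzyloxy)-2-[3,4-bis(benzyloxy)phenyl]chroman-3-yl]borane (not isolated) | C[C@H]1[C@H]([BH][C@H]3Cc4c(OCc5ccccc5)cc(OCc5ccccc5)cc4O[C@@H]3c3ccc(OCc4ccccc4)c(OCc4ccccc4)c3)C[C@@H]2C[C@H]1C2(C)C | intermediate
11 | (2R,3S)-5,7-bis(benzyloxy)-2-[3,4-bis(benzyloxy)phenyl]chroman-3-ol | O[C@H]1Cc2c(OCc3ccccc3)cc(OCc3ccccc3)cc2O[C@@H]1c1ccc(OCc2ccccc2)c(OCc2ccccc2)c1 | intermediate
12 | (2R)-5,7-bis(benzyloxy)-2-[3,4-bis(benzyloxy)phenyl]chroman-3-one | O=C1Cc2c(OCc3ccccc3)cc(OCc3ccccc3)cc2O[C@@H]1c1ccc(OCc2ccccc2)c(OCc2ccccc2)c1 | intermediate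
13 | (2R,3R)-5,7-bis(benzyloxy)-2-[3,4-bis(benzyloxy)phenyl]chroman-3-ol | O[C@@H]1Cc2c(OCc3ccccc3)cc(OCc3ccccc3)cc2O[C@@H]1c1ccc(OCc2ccccc2)c(OCc2ccccc2)c1 | intermediate
14 | 4-(benzyloxy)benzoyl chloride | O=C(Cl)c1ccc(OCc2ccccc2)cc1 | starting material
15 | (2R,3R)-5,7-bis(benzyloxy)-2-[3,4-bis(benzyloxy)phenyl]chroman-3-yl 4-(benzyloxy)benzoate | O=C(O[C@@H]1Cc2c(OCc3ccccc3)cc(OCc3ccccc3)cc2O[C@@H]1c1ccc(OCc2ccccc2)c(OCc2ccccc2)c1)c1ccc(OCc2ccccc2)cc1 | intermediate
16 | epicatechin 3-O-p-hydroxybenzoate, (2R,3R)-2-(3,4-dihydroxyphenyl)-5,7-dihydroxychroman-3-yl 4-hydroxybenzoate | O=C(O[C@@H]1Cc2c(O)cc(O)cc2O[C@@H]1c1ccc(O)c(O)c1)c1ccc(O)cc1 | target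

Total step count: 9. Longest linear sequence: 9 steps (1 to 16, steps 1–9); 6 and 14 are purchased.

Steps most likely to fail

Step 4. The copper-catalysed C–O ring closure may stall on the hindered, electron-rich aryl bromide while the ketone enolate is lost to over-alkylation or aldol self-condensation. The fallback forms the two bonds separately with known reactions, setting out from 3 and 6 and returning at 9. Claisen–Schmidt condensation of 6 with 3 (KOH, EtOH–THF) should give the chalcone (E)-1-[3,4-bis(benzyloxy)phenyl]-3-[2,4-bis(benzyloxy)-6-bromophenyl]prop-2-en-1-one F1. Conjugate reduction with [(Ph3P)CuH]6 should give 8, now isolated. Enolate O-arylation under zerovalent palladium catalysis (Pd2(dba)3, DPEphos, NaOt-Bu, toluene, 100 °C) should then close ring C to 9. This path also avoids the labile bromide 5.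

Step 5. Facial discrimination by the chiral borane may be poor, or hydroboration of the hindered alkene may be sluggish, leaving 11 and hence 12 with low enantiomeric purity. The fallback moves stereocontrol to a dynamic kinetic resolution; it sets out from 12 in whatever enantiomeric purity steps 5 and 6 deliver and returns at 13. Noyori-type transfer hydrogenation with RuCl(TsDPEN)(p-cymene) and HCO2H–Et3N replaces the hydride of step 7. C2 of the ketone should racemise through the enol under these conditions, and the catalyst should reduce one enantiomer faster to the cis alcohol, setting C2 and C3 together. The catalyst antipode that delivers (2R,3R) would be fixed in a preliminary run.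

Step 1. Formylation may occur at the position between the two benzyloxy groups, or benzyl ethers may be lost under the acidic chlorophosphate conditions. The fallback buys the regiochemistry instead of creating it; it does not set out from 1 but from commercial 2-bromo-4,6-dimethoxybenzaldehyde F2, and returns at 3. Demethylation with BBr3 (CH2Cl2, −78 °C to rt) should give 2-bromo-4,6-dihydroxybenzaldehyde F3. Benzylation (BnBr, K2CO3, DMF) should then give 3.

Further compounds
F1 | step 4 | (E)-1-[3,4-bis(benzyloxy)phenyl]-3-[2,4-bis(benzyloxy)-6-bromophenyl]prop-2-en-1-one | O=C(/C=C/c1c(Br)cc(OCc2ccccc2)cc1OCc1ccccc1)c1ccc(OCc2ccccc2)c(OCc2ccccc2)c1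
F0 | step 5 | none | none
F2 | step 1 | 2-bromo-4,6-dimethoxybenzaldehyde | COc1cc(OC)c(C=O)c(Br)c1
F3 | step 1 | 2-bromo-4,6-dihydroxybenzaldehyde | O=Cc1c(O)cc(O)cc1Br
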